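**Retrosynthetic overview**
1. The last steps only adjust functional groups. TFA removes two tert-butyl esters and the catechol acetonide, and the C3 methyl ester comes from a C3 aldehyde (Pinnick oxidation, then methylation).
2. Ring B is cut at C1–C2 and C3=C4. An (S)-diarylprolinol silyl ether Michael/aldol-condensation cascade joins a diarylmethane aldehyde with tert-butyl (E)-4-oxobut-2-enoate, sets C2 and lets C1 settle trans.
3. The ring A–CH2–ring C link is cut at C8a–C1 by an sp2–sp3 Suzuki coupling of an ortho-formylaryl boronate with a 4-(bromomethyl)-2-pyrone.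
4. Three branches of comparable size feed these two consecutive unions: the ring A piece from catechol, the ring C piece from methyl 3-methylbut-2-enoate and dimethyl oxalate, and the C4 enal ester from sorbic acid.
5. Ring order: ring A is bought, ring C is built first (vinylogous Claisen/lactonisation), and ring B is closed last in the cascade.

Assumption: the SMILES is read as the (1R,2S) trans isomer. C1–C8a are the positions of the 1,2-dihydronaphthalene core (C1 pyrone, C2 free acid, C3 methyl ester). In the acetonide-protected tricycles the same atoms are C5 (= C1), C6 (= C2), C7 (= C3) and C8 (= C4) of naphtho[2,3-d][1,3]dioxole.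

**Route**

Step 1
Reactants: 1 catechol (benzene-1,2-diol)
Product: 2 2,2-dimethyl-1,3-benzodioxole
Conditions: Me2C(OMe)2, p-TsOH·H2O (2 mol %), toluene, reflux, Soxhlet with 4 Å MS
Reagents that add atoms: 2,2-dimethoxypropane COC(C)(C)OC
Why: Acid-catalysed transketalisation is driven to the five-membered cyclic ketal by removing methanol, and this acetonide later falls off in the same acid step as the tert-butyl esters.

Step 2
Reactants: 2 2,2-dimethyl-1,3-benzodioxole
Product: 3 5,6-dibromo-2,2-dimethyl-1,3-benzodioxole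
Conditions: NBS (2.1 equiv), MeCN, 0 °C to rt
Reagents that add atoms: N-bromosuccinimide O=C1CCC(=O)N1Br
Why: In this electrophilic aromatic bromination each ring oxygen directs para, so positions 5 and 6 are brominated one after the other, and neutral NBS leaves the acid-labile ketal intact.

Step 3
Reactants: 3 5,6-dibromo-2,2-dimethyl-1,3-benzodioxole
Product: 5 6-bromo-2,2-dimethyl-1,3-benzodioxole-5-carbaldehyde, via arylmagnesium chloride 4 (not isolated)
Conditions: iPrMgCl·LiCl (1.1 equiv), THF, −15 °C; then DMF, −15 °C to rt; aq NH4Cl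
Reagents that add atoms: N,N-dimethylformamide CN(C)C=O
Why: Bromine–magnesium exchange occurs only once because the two C–Br bonds are equivalent and the electron-rich arylmagnesium resists a second exchange, the ortho-bromoaryl Grignard does not collapse to the aryne at −15 °C, and the DMF quench (Bouveault formylation) gives the aldehyde.

Step 4
Reactants: 5 6-bromo-2,2-dimethyl-1,3-benzodioxole-5-carbaldehyde
Product: 6 2,2-dimethyl-6-(4,4,5,5-tetramethyl-1,3,2-dioxaborolan-2-yl)-1,3-benzodioxole-5-carbaldehyde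
Conditions: B2pin2 (1.1 equiv), PdCl2(dppf) (3 mol %), KOAc (3 equiv), 1,4-dioxane, 85 °C
Reagents that add atoms: bis(pinacolato)diboron CC1(C)OB(OC1(C)C)B1OC(C)(C)C(C)(C)O1
Why: In this Miyaura borylation zerovalent palladium inserts into the C–Br bond activated by the ortho formyl group, and the weak base KOAc allows boryl transfer without touching the aldehyde or causing biaryl coupling.

Step 5
Reactants: 7 methyl 3-methylbut-2-enoate; 8 dimethyl oxalate
Product: 10 4-methyl-2-oxo-2H-pyran-6-carboxylic acid, via potassium dienolate 9 (not isolated)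
Conditions: KOMe (1.05 equiv), Et2O/MeOH, 0 °C to rt; then conc. aq HCl, reflux
Reagents that add atoms: water O
Why: A vinylogous (γ-selective) Claisen condensation of the dienolate of 7 with the non-enolisable oxalate gives the stabilised enolate 9, and hot aqueous acid then equilibrates the alkene geometry, lactonises the enol onto the distal ester to form ring C and hydrolyses the remaining methyl ester.

Step 6
Reactants: 10 4-methyl-2-oxo-2H-pyran-6-carboxylic acid
Product: 11 tert-butyl 4-methyl-2-oxo-2H-pyran-6-carboxylate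
Conditions: Cl3CC(=NH)Ot-Bu (2 equiv), BF3·OEt2 (5 mol %), CH2Cl2/THF, rt
Reagents that add atoms: tert-butyl 2,2,2-trichloroacetimidate CC(C)(C)OC(=N)C(Cl)(Cl)Cl
Why: Trichloroacetimidate esterification (acid-catalysed O-alkylation by a tert-butyl cation donor) avoids the bases and nucleophiles that would open the 2-pyrone.

Step 7
Reactants: 11 tert-butyl 4-methyl-2-oxo-2H-pyran-6-carboxylate
Product: 12 tert-butyl 4-(bromomethyl)-2-oxo-2H-pyran-6-carboxylate
Conditions: NBS (1.05 equiv), AIBN (5 mol %), PhCF3, 85 °C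
Reagents that add atoms: N-bromosuccinimide O=C1CCC(=O)N1Br
Why: In this Wohl–Ziegler bromination the 4-methyl group gives an allyl-type radical conjugated with the pyrone, the electron-poor ring resists ionic bromination, and one equivalent of NBS limits dibromide formation.

Step 8
Reactants: 13 sorbic acid ((2E,4E)-hexa-2,4-dienoic acid)
Product: 14 tert-butyl (2E,4E)-hexa-2,4-dienoate
Conditions: Cl3CC(=NH)Ot-Bu (1.5 equiv), BF3·OEt2 (5 mol %), CH2Cl2/cyclohexane, rt
Reagents that add atoms: tert-butyl 2,2,2-trichloroacetimidate CC(C)(C)OC(=N)C(Cl)(Cl)Cl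
Why: Trichloroacetimidate esterification installs the acid-labile ester under mild conditions that leave the diene geometry unchanged.

Step 9
Reactants: 14 tert-butyl (2E,4E)-hexa-2,4-dienoate
Product: 16 tert-butyl (E)-4-oxobut-2-enoate, via secondary ozonide 15 (not isolated)
Conditions: O3, CH2Cl2, −78 °C (Sudan Red 7B end point); then Me2S, −78 °C to rt
Reagents that add atoms: ozone [O-][O+]=O
Why: In this chemoselective ozonolysis the electrophilic ozone attacks the electron-richer γ,δ-alkene of the dienoate, the dye end point prevents over-oxidation, Me2S reduces ozonide 15, and the E geometry of the remaining alkene is untouched.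

Step 10
Reactants: 6 2,2-dimethyl-6-(4,4,5,5-tetramethyl-1,3,2-dioxaborolan-2-yl)-1,3-benzodioxole-5-carbaldehyde; 12 tert-butyl 4-(bromomethyl)-2-oxo-2H-pyran-6-carboxylate
Product: 17 tert-butyl 4-[(6-formyl-2,2-dimethyl-1,3-benzodioxol-5-yl)methyl]-2-oxo-2H-pyran-6-carboxylate
Conditions: Pd(PPh3)4 (5 mol %), K3PO4 (2 equiv), toluene/H2O 20:1, 60 °C, Ar
Reagents that add atoms: none
Why: In this Suzuki–Miyaura sp2–sp3 coupling zerovalent palladium adds readily to the allyl-type C–Br bond of 12, the aryl group is transferred from the phosphate-activated boronate, and reductive elimination is clean because the pyronylmethyl ligand has no β-hydrogen.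

Step 11
Reactants: 17 tert-butyl 4-[(6-formyl-2,2-dimethyl-1,3-benzodioxol-5-yl)methyl]-2-oxo-2H-pyran-6-carboxylate; 16 tert-butyl (E)-4-oxobut-2-enoate
Product: 19 tert-butyl (5R,6S)-5-[6-(tert-butoxycarbonyl)-2-oxo-2H-pyran-4-yl]-7-formyl-2,2-dimethyl-5,6-dihydronaphtho[2,3-d][1,3]dioxole-6-carboxylate, via Michael adduct dialdehyde 18 (not isolated)
Conditions: 16 (1.5 equiv), (S)-2-[diphenyl(trimethylsilyloxy)methyl]pyrrolidine (20 mol %), PhCO2H (20 mol %), CH2Cl2, 0 °C to rt, Ar
Reagents that add atoms: none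
Why: In this iminium–enamine Michael/aldol-condensation cascade the CH2 of 17 (acidified by the vinylogous lactone and the ortho-formylaryl group) adds to the β-carbon of the E-iminium ion of 16 on the face left open by the CPh2OTMS group of the (S)-catalyst, which sets C2 as S, the enamine then closes ring B on the aryl aldehyde and loses water, and the still acidic C1–H equilibrates in the amine/benzoate buffer to the more stable trans (1R) isomer.

Step 12
Reactants: 19 tert-butyl (5R,6S)-5-[6-(tert-butoxycarbonyl)-2-oxo-2H-pyran-4-yl]-7-formyl-2,2-dimethyl-5,6-dihydronaphtho[2,3-d][1,3]dioxole-6-carboxylate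
Product: 20 (5R,6S)-6-(tert-butoxycarbonyl)-5-[6-(tert-butoxycarbonyl)-2-oxo-2H-pyran-4-yl]-2,2-dimethyl-5,6-dihydronaphtho[2,3-d][1,3]dioxole-7-carboxylic acid
Conditions: NaClO2, NaH2PO4, 2-methylbut-2-ene (excess), t-BuOH/THF/H2O, 0 °C to rt
Reagents that add atoms: sodium chlorite [Na+].[O-]Cl=O
Why: Pinnick oxidation converts the enal into the acid at about pH 4 without touching the alkene, the pyrone or the two base-labile stereocentres, and the alkene scavenger removes HOCl before it can chlorinate ring A.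

Step 13
Reactants: 20 (5R,6S)-6-(tert-butoxycarbonyl)-5-[6-(tert-butoxycarbonyl)-2-oxo-2H-pyran-4-yl]-2,2-dimethyl-5,6-dihydronaphtho[2,3-d][1,3]dioxole-7-carboxylic acid
Product: 21 6-tert-butyl 7-methyl (5R,6S)-5-[6-(tert-butoxycarbonyl)-2-oxo-2H-pyran-4-yl]-2,2-dimethyl-5,6-dihydronaphtho[2,3-d][1,3]dioxole-6,7-dicarboxylate
Conditions: TMSCHN2 (1.1 equiv), toluene/MeOH 4:1, 0 °C
Reagents that add atoms: (trimethylsilyl)diazomethane C[Si](C)(C)C=[N+]=[N-]
Why: In this diazoalkane esterification proton transfer from the only free carboxylic acid triggers methylation under essentially neutral conditions, so neither stereocentre can epimerise and the new methyl ester stays differentiated from the two tert-butyl esters.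

Step 14
Reactants: 21 6-tert-butyl 7-methyl (5R,6S)-5-[6-(tert-butoxycarbonyl)-2-oxo-2H-pyran-4-yl]-2,2-dimethyl-5,6-dihydronaphtho[2,3-d][1,3]dioxole-6,7-dicarboxylate
Product: 22 (1R,2S)-1-(6-carboxy-2-oxo-2H-pyran-4-yl)-6,7-dihydroxy-3-(methoxycarbonyl)-1,2-dihydronaphthalene-2-carboxylic acid (CNP0333269.1)
Conditions: TFA/CH2Cl2/H2O 50:45:5, 0 °C to rt
Reagents that add atoms: none
Why: In this global acidolysis TFA cleaves both tert-butyl esters by E1-type loss of isobutene and hydrolyses the catechol ketal, while the methyl ester, the pyrone and the C1 and C2 stereocentres, which are labile only to base, survive.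

**Compound list**
1 | catechol (benzene-1,2-diol) | Oc1ccccc1O | starting material
2 | 2,2-dimethyl-1,3-benzodioxole | CC1(C)Oc2ccccc2O1 | intermediate
3 | 5,6-dibromo-2,2-dimethyl-1,3-benzodioxole | CC1(C)Oc2cc(Br)c(Br)cc2O1 | intermediate
4 | (6-bromo-2,2-dimethyl-1,3-benzodioxol-5-yl)magnesium chloride (not isolated) | CC1(C)Oc2cc(Br)c([Mg]Cl)cc2O1 | intermediate
5 | 6-bromo-2,2-dimethyl-1,3-benzodioxole-5-carbaldehyde | CC1(C)Oc2cc(Br)c(C=O)cc2O1 | intermediate
6 | 2,2-dimethyl-6-(4,4,5,5-tetramethyl-1,3,2-dioxaborolan-2-yl)-1,3-benzodioxole-5-carbaldehyde | CC1(C)Oc2cc(C=O)c(cc2O1)B1OC(C)(C)C(C)(C)O1 | intermediate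
7 | methyl 3-methylbut-2-enoate | COC(=O)C=C(C)C | starting material
8 | dimethyl oxalate | COC(=O)C(=O)OC | starting material
9 | potassium 1,6-dimethoxy-4-methyl-1,6-dioxohexa-2,4-dien-2-olate (alkene geometry not fixed, not isolated) | COC(=O)C([O-])=CC(C)=CC(=O)OC.[K+] | intermediate
10 | 4-methyl-2-oxo-2H-pyran-6-carboxylic acid | Cc1cc(C(=O)O)oc(=O)c1 | intermediate
11 | tert-butyl 4-methyl-2-oxo-2H-pyran-6-carboxylate | Cc1cc(C(=O)OC(C)(C)C)oc(=O)c1 | intermediate
12 | tert-butyl 4-(bromomethyl)-2-oxo-2H-pyran-6-carboxylate | BrCc1cc(C(=O)OC(C)(C)C)oc(=O)c1 | intermediate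
13 | sorbic acid, (2E,4E)-hexa-2,4-dienoic acid | C/C=C/C=C/C(=O)O | starting material
14 | tert-butyl (2E,4E)-hexa-2,4-dienoate | C/C=C/C=C/C(=O)OC(C)(C)C | intermediate
15 | tert-butyl (E)-3-(5-methyl-1,2,4-trioxolan-3-yl)prop-2-enoate (cis/trans ozonide mixture, not isolated) | CC1OOC(/C=C/C(=O)OC(C)(C)C)O1 | intermediate
16 | tert-butyl (E)-4-oxobut-2-enoate | O=C/C=C/C(=O)OC(C)(C)C | intermediate
17 | tert-butyl 4-[(6-formyl-2,2-dimethyl-1,3-benzodioxol-5-yl)methyl]-2-oxo-2H-pyran-6-carboxylate | CC1(C)Oc2cc(C=O)c(Cc3cc(C(=O)OC(C)(C)C)oc(=O)c3)cc2O1 | intermediate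
18 | tert-butyl 4-[(1R,2R)-2-(tert-butoxycarbonyl)-1-(6-formyl-2,2-dimethyl-1,3-benzodioxol-5-yl)-4-oxobutyl]-2-oxo-2H-pyran-6-carboxylate (same spatial arrangement as 19; not isolated) | O=Cc1cc2OC(C)(C)Oc2cc1[C@@H](c1cc(C(=O)OC(C)(C)C)oc(=O)c1)[C@@H](CC=O)C(=O)OC(C)(C)C | intermediate
19 | tert-butyl (5R,6S)-5-[6-(tert-butoxycarbonyl)-2-oxo-2H-pyran-4-yl]-7-formyl-2,2-dimethyl-5,6-dihydronaphtho[2,3-d][1,3]dioxole-6-carboxylate (trans) | O=CC1=Cc2cc3OC(C)(C)Oc3cc2[C@@H](c2cc(C(=O)OC(C)(C)C)oc(=O)c2)[C@@H]1C(=O)OC(C)(C)C | intermediate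
20 | (5R,6S)-6-(tert-butoxycarbonyl)-5-[6-(tert-butoxycarbonyl)-2-oxo-2H-pyran-4-yl]-2,2-dimethyl-5,6-dihydronaphtho[2,3-d][1,3]dioxole-7-carboxylic acid (trans) | OC(=O)C1=Cc2cc3OC(C)(C)Oc3cc2[C@@H](c2cc(C(=O)OC(C)(C)C)oc(=O)c2)[C@@H]1C(=O)OC(C)(C)C | intermediate
21 | 6-tert-butyl 7-methyl (5R,6S)-5-[6-(tert-butoxycarbonyl)-2-oxo-2H-pyran-4-yl]-2,2-dimethyl-5,6-dihydronaphtho[2,3-d][1,3]dioxole-6,7-dicarboxylate (trans) | COC(=O)C1=Cc2cc3OC(C)(C)Oc3cc2[C@@H](c2cc(C(=O)OC(C)(C)C)oc(=O)c2)[C@@H]1C(=O)OC(C)(C)C | intermediate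
22 | (1R,2S)-1-(6-carboxy-2-oxo-2H-pyran-4-yl)-6,7-dihydroxy-3-(methoxycarbonyl)-1,2-dihydronaphthalene-2-carboxylic acid (trans) | COC(=O)C1=Cc2cc(O)c(O)cc2[C@@H](c2cc(C(=O)O)oc(=O)c2)[C@@H]1C(=O)O | target

**Step count**
- Total step count: 14.
- Longest linear sequence: 9 steps (steps 1–4 and 10–14).
- The pyrone branch runs 8 steps to the target and the enal branch 6.

**Steps most likely to fail**

Step 11 (cascade). The secondary amine may add to the electrophilic pyrone, 17 may be too weak a carbon acid, or 19 may lose its C2 configuration through its dienamine.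
- The fallback sets out from 17 and comes back at 21, so 19 and 20 are bypassed.
- Ring B is closed at the ester oxidation level by a Michael/Horner–Wadsworth–Emmons domino under chiral ion-pair (phase-transfer) control instead of iminium catalysis.
- Exhaustive ozonolysis of 14 (excess O3, then Me2S) gives tert-butyl glyoxylate F1.
- An Arbuzov reaction of trimethyl phosphite with methyl bromoacetate gives trimethyl phosphonoacetate F2.
- Knoevenagel condensation of the two (TiCl4, N-methylmorpholine, THF) gives 4-tert-butyl 1-methyl 2-(dimethoxyphosphoryl)but-2-enedioate F3.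
- The union uses solid Cs2CO3 and O-allyl-N-(9-anthracenylmethyl)cinchoninium or -cinchonidinium bromide (the pseudoenantiomer is chosen for the required face) in toluene at −40 °C. The carbanion of 17 adds to the CH terminus of F3 to give the phosphonate Michael adduct F4.
- The stabilised phosphonate carbanion of F4 olefinates the neighbouring aryl aldehyde and delivers 21 directly.
- The sense of induction here is not predictable in advance.

Step 10 (Suzuki union). The ortho-formyl boronate 6 can protodeboronate, and the phosphate base can hydrolyse the pyrone or trigger self-condensation of the acidic product 17.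
- The fallback sets out from 5 and comes back at 17, so step 4 is dropped. It exchanges the base-dependent boron chemistry for a base-free tin coupling.
- Compound 5 is stannylated (Bu3SnSnBu3, Pd(PPh3)4, toluene, 110 °C) to 2,2-dimethyl-6-(tributylstannyl)-1,3-benzodioxole-5-carbaldehyde F5.
- F5 undergoes Stille coupling with 12 under neutral conditions (Pd2(dba)3, AsPh3, THF, 50 °C).

Step 7 (radical bromination). Ring bromination at C3, dibromide formation or HBr-induced loss of the tert-butyl ester may dominate.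
- The fallback sets out from 11 and comes back at 12. It uses the acidity of the 4-methyl group instead of radical chemistry.
- Condensation with DMF dimethyl acetal (DMF, 90 °C) gives tert-butyl 4-[(E)-2-(dimethylamino)ethenyl]-2-oxo-2H-pyran-6-carboxylate F6.
- NaIO4 in THF/H2O cleaves the enamine to tert-butyl 4-formyl-2-oxo-2H-pyran-6-carboxylate F7.
- NaBH(OAc)3 reduces only the aldehyde, giving tert-butyl 4-(hydroxymethyl)-2-oxo-2H-pyran-6-carboxylate F8.
- An Appel reaction (CBr4, PPh3, CH2Cl2, 0 °C) returns 12.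

**Further compounds**
F1 | step 11 | tert-butyl glyoxylate | O=CC(=O)OC(C)(C)C
F2 | step 11 | trimethyl phosphonoacetate | COC(=O)CP(=O)(OC)OC
F3 | step 11 | 4-tert-butyl 1-methyl 2-(dimethoxyphosphoryl)but-2-enedioate (E/Z mixture) | COC(=O)C(=CC(=O)OC(C)(C)C)P(=O)(OC)OC
F4 | step 11 | phosphonate Michael adduct of 17 and F3 (C1 and C2 arranged as in 21, epimers at C3, not isolated) | O=Cc1cc2OC(C)(C)Oc2cc1[C@@H](c1cc(C(=O)OC(C)(C)C)oc(=O)c1)[C@@H](C(C(=O)OC)P(=O)(OC)OC)C(=O)OC(C)(C)C
F5 | step 10 | 2,2-dimethyl-6-(tributylstannyl)-1,3-benzodioxole-5-carbaldehyde | CCCC[Sn](CCCC)(CCCC)c1cc2OC(C)(C)Oc2cc1C=O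
F6 | step 7 | tert-butyl 4-[(E)-2-(dimethylamino)ethenyl]-2-oxo-2H-pyran-6-carboxylate | CN(C)/C=C/c1cc(C(=O)OC(C)(C)C)oc(=O)c1
F7 | step 7 | tert-butyl 4-formyl-2-oxo-2H-pyran-6-carboxylate | O=Cc1cc(C(=O)OC(C)(C)C)oc(=O)c1
F8 | step 7 | tert-butyl 4-(hydroxymethyl)-2-oxo-2H-pyran-6-carboxylate | OCc1cc(C(=O)OC(C)(C)C)oc(=O)c1
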